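(The data stem from a simulated flask for substances that don't exist; noise was put on by code.)

Start from the plateaus.

all flasks: first end groups 0.25 M

| run | second end groups | remark | time |
|---|---|---|---|
| Saturday's | 0.12 M | run made earlier |  |
| Thursday's | 0.19 M | run made earlier |  |
| flask | 0.250 M |  | 10 d |

| run | time / d | links / % | first end groups / % |
|---|---|---|---|
| Saturday's | 1.67 | 37.1 | 64.1 |
| Saturday's | 3.00 | 36.1 | 63.4 |
| Saturday's | 5.00 | 36.1 | 63.9 |
| Saturday's | 6.00 | 36.5 | 63.3 |
| Saturday's | 8.00 | 36.8 | 63.6 |
| Saturday's | 10.0 | 37.1 | 63.8 |
| Thursday's | 1.67 | 52.7 | 46.5 |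
| Thursday's | 3.00 | 53.5 | 46.3 |
| Thursday's | 5.00 | 53.1 | 47.1 |
| Thursday's | 6.00 | 54.2 | 47.6 |
| Thursday's | 8.00 | 53.3 | 47.2 |
| Thursday's | 10.0 | 53.1 | 46.2 |

(each reading ± 0.5 percentage points)

- each molecule carries two end groups: a chain counts once for every two ends that are left, dead ends included; the units are half of the end groups of the two monomers charged
- what has gone from first end groups into another species counts as reacted, even if it can come back

1. average number of monomer units in a chain (unreacted monomers counted as chains of one) at 10 d
2. part of the first end groups that has reacted at 10 d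

Write A, B and L for the concentrations of first end groups, second end groups and links. On the first rung of the time ladder stands linking. Saturday's links read 37.1 % at 1.67 d and 37.1 % at 10.0 d, and Thursday's read 52.7 % and 53.1 %, differences no larger than the scatter of 0.5 percentage points. So the readings already stand on their plateau at your first reading.

On the next rung, days long, you see no drift. Averaged over each run, Saturday gives L = 36.6 % and A = 63.7 %, and Thursday gives L = 53.3 % and A = 46.8 %. Each pair sums to about the charge, so B is its charge minus L.

The ratio L/(AB) then reads 20.2 M⁻¹ on Saturday and 20.1 M⁻¹ on Thursday, from different charges. Carry their mean, the link ratio K, which is the equilibrium constant: 20.1 M⁻¹.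

In your balanced flask A = B = y, and K = (cA − y)/y² gives y = 0.0893 M. Units are cA and chains are y, so I expect dp = 2.80 and c = 64.3 %.

A small disturbance of L decays at a rate proportional to A + B + 1/K. This flask's free ends, 0.179 M, are more than Thursday's 0.174 M and less than Saturday's 0.188 M. So it should relax about as they did, in less than 1.67 d, which is shorter than the asked 10 d.

The forecast, reasoning that “The agreement suggests simple reversible linking”, gave dp = 2.79 (2.69 to 2.89) and c = 64.2 % (62.8 % to 65.5 %), which differ slightly from my dp and c.

The flask gives dp = 2.79 and c = 64.2 %, with first end groups at 35.8 % after 1.00 d and 35.8 % after 10.0 d.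

    first end groups + second end groups ⇌ links (K = 20.0 M⁻¹, k = 8.80 M⁻¹ h⁻¹)

Now take the neighbouring flask with 0.42 M of first end groups and 0.250 M of second end groups, which are the limiting reagent at 0.595 equiv. With K, links x follow from K(A₀ − x)(B₀ − x) = x, where A₀ and B₀ are the charges, and x = 0.203 M. That reckons c = 48.3 % and dp = 2.54. The neighbouring flask gives c = 48.4 % and dp = 2.54, with 18.7 % of its second end groups left.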